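At early times the two hands of the flask fall alike, 48% and 48% at 10.0 s, and they part later, so we count in decades: the powers of ten of its own charge that each hand has lost.

| flask | left-handed substrate | right-handed substrate | gas | remark | time |
|---|---|---|---|---|---|
| midnight | 0.057 M | 0.057 M | 4.9 mM (held) | the very flask that is asked about, followed so far |  |
| flask | 0.057 M | 0.057 M | 4.9 mM (held) |  | 10 min |

midnight run (percent of the left-handed substrate and right-handed substrate together charged)

| time / s | left-handed substrate / % | right-handed substrate / % |
|---|---|---|
| 10.0 | 48 | 48 |
| 20.0 | 46 | 47 |
| 50.0 | 40 | 41 |
| 120 | 27 | 34 |

(each reading ± 1.5 percentage points)

- partner is single-handed; left-handed substrate and right-handed substrate are mirror images of each other, charged as a racemate, each of them at the stated concentration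
- at the start none of partner is dissolved
- the numbers in the tables scatter by 1.5 percentage points (one standard deviation)
- steps that have been proposed: partner + left-handed substrate -> left-handed product; partner + right-handed substrate -> right-handed product; left-handed substrate <-> achiral form; right-handed substrate <-> achiral form; left-handed product <-> right-handed product; achiral form -> decomposed reagent; gas <-> partner
- what has gone into achiral form counts as reacted
- an excess is the difference of the two amounts in percent of their sum
- an excess is below zero if the other one leads
- the handed part of partner does not stay in what it makes, so the products of the two hands are mirror images too

* part of the left-handed substrate and right-handed substrate charged together that has reacted at 10 min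
* excess of left-handed product over right-handed product in the product at 10 min
* excess of right-handed substrate over left-handed substrate among what is left of the two at 10 min

By 120 s the left-handed substrate has lost 0.268 decades and the right-handed substrate 0.167. Their quotient, a reading of 1.60, is our number: decades lost by the left hand per decade lost by the right, an apparent selectivity factor.

Held straight, the decades grow 5.00-fold up to 10 min. The left-handed substrate then keeps 4.59% of its charge and the right-handed substrate 14.5%, so we reckon c at 90.4% and eS at 52.0%. One number is not enough, though. At 50.0 s the same quotient reads 1.12, lower, so it drifts. And the readings hold no product, so it gives us no eP.

The forecast gave c 90%, eP 65% and eS 65%, an eS higher than ours, from its own extrapolation: “Extrapolating 480 s further gives left about 2% and right about 6–9%, so c is near 90%”.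

The flask gives c 87.3%, eP 6.23% and eS 52.5%.

    partner + left-handed substrate → left-handed product (k = 0.860 /M/s)
    partner + right-handed substrate → right-handed product (k = 0.0116 /M/s)
    left-handed substrate ⇌ achiral form (K = 0.671, k = 0.00413 /s)
    right-handed substrate ⇌ achiral form (K = 0.671, k = 0.00413 /s)
    left-handed product ⇌ right-handed product (k = 0.00509 /s)
    achiral form → decomposed reagent (k = 0.0162 /s)
    gas ⇌ partner, rate k7*(csat - [partner]) (kL = 0.0741 /s)

At 10 min the flask has kept 6.1% of the left-handed substrate charged and 19% of the right-handed, and these give the quotient as 1.71, against our 1.60. The product lies outside that number. Its excess stands at 74.4% after 1.00 min and falls because left-handed product and right-handed product interconvert, with a relaxation half-life of 1.13 min, short against 10 min. With that step taken away, the flask shows an eP of 95.7%, not 6.23%.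

(The numbers in the tables stem from a simulated flask for an exercise.)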